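The readings are calculated on assumed constants, and the scatter is random.

Once starting material has been consumed, target plus over-reaction product stays near the charge in the earlier runs: 101% at the last delta reading, where starting material reads 0%, and 98.8% at the last epsilon reading. The share asked for is therefore the fraction of formed target that has survived. Target in delta falls to 23.9% with no plateau in the readings, so over-reaction product is the end state in view, and the share is a matter of kinetic control: how far along that road the flask stands when stopped.

| flask | starting material | target | temperature | remark | time |
|---|---|---|---|---|---|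
| epsilon | 0.050 M | 0.50 mM | −35 °C | run made earlier |  |
| delta | 0.050 M | 0.75 mM | −8 °C | run made earlier |  |
| eta | 0.10 M | 1 mM | −35 °C | run made earlier |  |
| spring | 0.050 M | 1.00 mM | 0 °C |  | 6.0 min |
| dawn | 0.050 M | 1.00 mM | 15 °C |  | 6.0 min |
| winter | 0.050 M | 1.00 mM | −30 °C |  | 6.0 min |
| summer | 0.050 M | 1.00 mM | −15 °C |  | 6.0 min |

- epsilon (time / min: target / %, over-reaction product / %, starting material / %): 3.00: 70.2, 0.9, 28.7; 5.00: 97.2, 1.5, 1.0; 8.00: 96.8, 2.9, 0.5; 15.0: 93.8, 6.6, 0; 30.0: 85.8, 13.0, 0.4
- delta (time / min: target / %, over-reaction product / %, starting material / %): 0.500: 93.3, 7.4, 0.3; 1.50: 73.6, 27.1, 0.8; 3.00: 50.6, 50.8, 0.2; 4.00: 39.6, 60.8, 0; 6.00: 23.9, 76.8, 0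
- eta (time / min: target / %, over-reaction product / %, starting material / %): 8.00: 96.0, 4.2, 0; 15.0: 92.1, 7.6, 0; 25.0: 87.2, 11.8, 0; 30.0: 85.0, 14.5, 0

(standard deviation of a reading: 0.5 percentage points)

* the flask with the highest share of target in all that became target or over-reaction product ("all alike" if they lie within 1.5 percentage points) (spring / dawn / winter / summer / all alike)
* share of target in all that became target or over-reaction product, spring
* share of target in all that became target or over-reaction product, dawn
* share of target in all that became target or over-reaction product, winter
* share of target in all that became target or over-reaction product, summer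



The runs seem at odds. Delta at −8 °C reads 0.3% starting material at 0.500 min, while epsilon at −35 °C still reads 28.7% at 3.00 min; yet delta ends at 23.9% target after 6.00 min, and epsilon reads 96.8% after 8.00 min. The quicker flask reads less target.

Two clocks clear this up. Late in each run the logarithm of target falls linearly, with first-order loss constant k_d read as 0.00548 min⁻¹ in epsilon and 0.248 min⁻¹ in delta, a factor of 45.3. Extrapolating each line back to the full charge gives a formation moment t_f of 2.07 min in epsilon and 0.220 min in delta, a factor of 9.41. Between these runs, then, loss gains more than formation does.

The reckoning here takes k_d as free of the charges, which epsilon and eta can show only at one ratio of target to starting material, with an activation energy of 74.1 kJ mol⁻¹, and takes t_f from the nearest run. Winter then has k_d of 0.0118 min⁻¹, and its survival S, the fraction of formed target still standing, exp(−k_d(t − t_f)), comes to 95.5%. Summer has 0.0995 min⁻¹ and S of 56.2%.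

The forecast names winter, with 90% there, 46% in summer, 1.2% in spring and 0% in dawn. On its constant it says: “I therefore assume k scales with that ratio, though the runs do not prove it.” Its summer constant is 0.15/min, against 0.0995 min⁻¹ in the reckoning here.

The flasks give winter as best, with 94.6%; summer gives 57.0%, which is 11 percentage points above the forecast, spring 2.05% and dawn 0%.

    starting material + target → 2 target (k = 12.0 M⁻¹ s⁻¹, Ea = 46.0 kJ mol⁻¹)
    starting material → target (k = 1.60 × 10⁻⁴ s⁻¹, Ea = 88.0 kJ mol⁻¹)
    2 starting material → homo dimer (k = 0.0150 M⁻¹ s⁻¹, Ea = 39.0 kJ mol⁻¹)
    target → over-reaction product (k = 0.0110 s⁻¹, Ea = 74.0 kJ mol⁻¹)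
    (constants at 0 °C)

In winter the half-life of target by its step to over-reaction product, 58.5 min, is far longer than the 0.46 min of starting material by the step with target at 1.32 min. Winter holds 95.5% target at 6.00 min. S stood at 95.5% for winter's 94.6% and 56.2% for summer's 57.0%. Carried to spring, S gives 2.17%, and spring gives 2.05%.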